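**Retrosynthetic overview**

1. Feature: in the five-membered ring C1–C2–C3–C3a–C7a, H-1, H-2 and H-3 lie on one face, so the aroyl at C1, the aryl at C2 and the aryl at C3 are all cis. C1 is α to the ketone and can epimerise, so this contra-thermodynamic triad reads as H2 added to one face of a flat indene and is best set last.
2. Key disconnection: C1–H and C2–H, and C3–H through racemisation. Racemic hexa-O-benzylcaraphenol C, a 3-aroyl-1,2-diaryl-1H-indene, is hydrogenated enantioconvergently. Its H-3 is so acidic (10π indenide/fulvenolate) that it carries no fixed stereocentre, so all three stereocentres are set as a group.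
3. The only ring to be made, the cyclopentene C1–C2–C3–C3a–C7a, is closed at C1=C2 by a 5-exo aldol condensation of a 1,6-diketone.
4. The diketone is the C3–C3a dimer of one C14 deoxybenzoin. Enolate carbon C3 and electron-rich arene carbon C3a have like polarity and are joined by umpolung of one half as a diazo ketone/gold carbene.
5. The monomer comes from 4′-benzyloxyacetophenone and 3,5-bis(benzyloxy)bromobenzene by Pd α-arylation. Neutral hydrogenolysis of six benzyl ethers ends the route.

Key step: step 5

Remark on the chemistry: the SMILES is read as (1R,2R,3R) with the three ring substituents mutually cis (H-1, H-2, H-3 on one face), and the route is built for exactly this isomer; atom labels C1–C7a are those of the indane core of the target and are kept for the same atoms in all precursors.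

**Step 1**
Reactants: 1 1-[4-(benzyloxy)phenyl]ethan-1-one; 2 1,3-bis(benzyloxy)-5-bromobenzene
Product: 3 2-[3,5-bis(benzyloxy)phenyl]-1-[4-(benzyloxy)phenyl]ethan-1-one (the C14 deoxybenzoin monomer)
Conditions: Pd2(dba)3 (1 mol %), Xantphos (2.5 mol %), NaOtBu, THF, 70 °C
Reagents that add atoms: none
Why: Palladium-catalysed ketone α-arylation (Buchwald–Hartwig type), in which the methyl ketone enolate couples with the unhindered aryl bromide and the more acidic, bulkier product enolate resists a second arylation; no stereocentre is formed.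

**Step 2**
Reactants: 3 2-[3,5-bis(benzyloxy)phenyl]-1-[4-(benzyloxy)phenyl]ethan-1-one
Product: 4 2-[3,5-bis(benzyloxy)phenyl]-1-[4-(benzyloxy)phenyl]-2-diazoethan-1-one
Conditions: p-ABSA, DBU, MeCN, 0 °C to rt
Reagents that add atoms: 4-acetamidobenzenesulfonyl azide (p-ABSA), CC(=O)Nc1ccc(cc1)S(=O)(=O)N=[N+]=[N-]
Why: Regitz diazo transfer, in which the doubly activated benzylic CH2 of the deoxybenzoin is deprotonated by DBU and takes up N2 from the sulfonyl azide, turning the nucleophilic enolate carbon (future C3) into a carbene precursor.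

**Step 3**
Reactants: 3 2-[3,5-bis(benzyloxy)phenyl]-1-[4-(benzyloxy)phenyl]ethan-1-one (2 equiv, excess recovered); 4 2-[3,5-bis(benzyloxy)phenyl]-1-[4-(benzyloxy)phenyl]-2-diazoethan-1-one
Product: 5 rac-2-[2,4-bis(benzyloxy)-6-{2-[4-(benzyloxy)phenyl]-2-oxoethyl}phenyl]-2-[3,5-bis(benzyloxy)phenyl]-1-[4-(benzyloxy)phenyl]ethan-1-one (1,6-diketone, the C3–C3a dimer)
Conditions: (2,4-tBu2C6H3O)3PAuCl (5 mol %), AgSbF6 (5 mol %), CH2Cl2, rt, slow addition of 4
Reagents that add atoms: none
Why: Gold-carbene aromatic C–H functionalisation (electrophilic aromatic substitution by a donor/acceptor carbenoid), in which the carbenoid from 4 should attack the only strongly activated ring of 3 para to a benzyloxy group (the equivalent positions C2/C6 of that ring, which become C3a), slow addition keeps 4 from reacting with itself, and the new centre C3 is formed racemic and is meant to stay labile.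

**Step 4**
Reactants: 5 the 1,6-diketone
Product: 7 rac-{1-[3,5-bis(benzyloxy)phenyl]-5,7-bis(benzyloxy)-2-[4-(benzyloxy)phenyl]-1H-inden-3-yl}[4-(benzyloxy)phenyl]methanone (hexa-O-benzylcaraphenol C), via potassium [4-(benzyloxy)phenyl]{4,6-bis(benzyloxy)-3-[3,5-bis(benzyloxy)phenyl]-2-[4-(benzyloxy)phenyl]-1H-inden-1-ylidene}methanolate 6 (not isolated)
Conditions: KOH, EtOH–THF, 50 °C, Ar; then AcOH, 0 °C
Reagents that add atoms: none
Why: Intramolecular aldol condensation (5-exo-trig, then E1cB), in which only attack of the C1 enolate on the C2 ketone gives an adduct that can lose water, the alternative adduct from the C3 enolate has no α-hydrogen and reverts, deprotonation to the aromatic indenide/fulvenolate 6 makes the closure irreversible, and protonation gives the conjugated enone as a racemate.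

**Step 5**
Reactants: 7 rac-hexa-O-benzylcaraphenol C
Product: 9 {(1R,2R,3R)-3-[3,5-bis(benzyloxy)phenyl]-4,6-bis(benzyloxy)-2-[4-(benzyloxy)phenyl]-2,3-dihydro-1H-inden-1-yl}[4-(benzyloxy)phenyl]methanone (aroyl, aryl and aryl all cis), via triethylammonium indenide/fulvenolate 8 (not isolated)
Conditions: [Rh(cod)2]BF4 (5 mol %), Josiphos (Ph2P/tBu2P type, 5.5 mol %), Et3N (20 mol %), H2 (50 bar), THF–MeOH, 40 °C
Reagents that add atoms: none
Why: Proposed new method: Et3N reversibly removes H-3 of 7, which is doubly benzylic, part of a cyclopentadiene unit and vinylogously α to the aroyl group, to give the planar achiral 10π indenide/fulvenolate 8, so that (R)- and (S)-7 interconvert while a cationic Rh(I)–ferrocenyldiphosphine catalyst, bound to the ketone oxygen and to C1=C2, adds H2 suprafacially to only one of them. The closest known reaction types are the Rh/ferrocenyldiphosphine asymmetric hydrogenation of tetrasubstituted 2-substituted cyclopent-1-enyl aryl ketones to the cis ketones, the asymmetric hydrogenation of tetrasubstituted indenes to cis-indanes, and dynamic kinetic resolutions in which a base-racemised cyclopentenone is reduced enantioselectively at its C=C bond; new is their combination on a 1,2-diaryl-3-aroylindene. No ring is closed; the bonds formed are C1–H and C2–H, and C3–H is re-formed until it has the right configuration. C1 and C2 are set relative to each other by the syn addition of H2 and relative to C3 by the pseudoaxial 3,5-bis(benzyloxy)phenyl group, which leaves open only the face that already bears H-3, hence the all-cis triad, while C3 and the absolute sense are set by the ligand, whose preferred alkene face is the open one only in (S)-7 (the same spatial arrangement as 3R in 9; the hand of the ligand that meets this is fixed in a first experiment). The step needs C=C over C=O and O-benzyl selectivity, which homogeneous Rh–diphosphine catalysts show, and it needs racemisation of 7 without epimerisation of 9 at C1. The latter is secured by the substrate itself, since loss of H-3 from 7 gives an aromatic, acyl-stabilised anion whereas 9 is an ordinary α-aryl ketone estimated to be many pK units less acidic, so that a tertiary amine should touch only 7.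

**Step 6**
Reactants: 9 hexa-O-benzyl derivative of the target
Product: 10 [(1R,2R,3R)-3-(3,5-dihydroxyphenyl)-4,6-dihydroxy-2-(4-hydroxyphenyl)-2,3-dihydro-1H-inden-1-yl](4-hydroxyphenyl)methanone
Conditions: H2 (1 atm), 10 % Pd/C, EtOAc–MeOH, rt
Reagents that add atoms: none
Why: Heterogeneous hydrogenolysis of aryl benzyl ethers under neutral conditions, as in the debenzylation of benzyloxy aryl ketones, in which no acid or base touches the epimerisable C1 and the emerging 4-hydroxyphenyl ketone is too electron-rich to be reduced at 1 atm, so that all three stereocentres are carried through unchanged.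

**Compound list**

1 | 1-[4-(benzyloxy)phenyl]ethan-1-one | CC(=O)c1ccc(OCc2ccccc2)cc1 | starting material
2 | 1,3-bis(benzyloxy)-5-bromobenzene | Brc1cc(OCc2ccccc2)cc(OCc2ccccc2)c1 | starting material
3 | 2-[3,5-bis(benzyloxy)phenyl]-1-[4-(benzyloxy)phenyl]ethan-1-one | O=C(Cc1cc(OCc2ccccc2)cc(OCc2ccccc2)c1)c1ccc(OCc2ccccc2)cc1 | intermediate
4 | 2-[3,5-bis(benzyloxy)phenyl]-1-[4-(benzyloxy)phenyl]-2-diazoethan-1-one | O=C(C(=[N+]=[N-])c1cc(OCc2ccccc2)cc(OCc2ccccc2)c1)c1ccc(OCc2ccccc2)cc1 | intermediate
5 | rac-2-[2,4-bis(benzyloxy)-6-{2-[4-(benzyloxy)phenyl]-2-oxoethyl}phenyl]-2-[3,5-bis(benzyloxy)phenyl]-1-[4-(benzyloxy)phenyl]ethan-1-one | O=C(Cc1cc(OCc2ccccc2)cc(OCc2ccccc2)c1C(C(=O)c1ccc(OCc2ccccc2)cc1)c1cc(OCc2ccccc2)cc(OCc2ccccc2)c1)c1ccc(OCc2ccccc2)cc1 | intermediate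
6 | potassium indenide/fulvenolate of 7 (planar, achiral) | [K+].[O-]C(c1ccc(OCc2ccccc2)cc1)=C1C(c2ccc(OCc3ccccc3)cc2)=C(c2cc(OCc3ccccc3)cc(OCc3ccccc3)c2)c2c(OCc3ccccc3)cc(OCc3ccccc3)cc12 | intermediate
7 | rac-hexa-O-benzylcaraphenol C | O=C(c1ccc(OCc2ccccc2)cc1)C1=C(c2ccc(OCc3ccccc3)cc2)C(c2cc(OCc3ccccc3)cc(OCc3ccccc3)c2)c2c(OCc3ccccc3)cc(OCc3ccccc3)cc12 | intermediate
8 | triethylammonium indenide/fulvenolate of 7 (planar, achiral) | CC[NH+](CC)CC.[O-]C(c1ccc(OCc2ccccc2)cc1)=C1C(c2ccc(OCc3ccccc3)cc2)=C(c2cc(OCc3ccccc3)cc(OCc3ccccc3)c2)c2c(OCc3ccccc3)cc(OCc3ccccc3)cc12 | intermediate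
9 | (1R,2R,3R)-hexa-O-benzyl derivative of the target (all-cis) | O=C(c1ccc(OCc3ccccc3)cc1)[C@H]1c2cc(OCc3ccccc3)cc(OCc3ccccc3)c2[C@@H](c2cc(OCc3ccccc3)cc(OCc3ccccc3)c2)[C@H]1c1ccc(OCc3ccccc3)cc1 | intermediate
10 | [(1R,2R,3R)-3-(3,5-dihydroxyphenyl)-4,6-dihydroxy-2-(4-hydroxyphenyl)-2,3-dihydro-1H-inden-1-yl](4-hydroxyphenyl)methanone | O=C(c1ccc(O)cc1)[C@H]1c2cc(O)cc(O)c2[C@@H](c2cc(O)cc(O)c2)[C@H]1c1ccc(O)cc1 | target

**Step count**

Total step count: 6.
Longest linear sequence: 6 (1 → 3 → 4 → 5 → 7 → 9 → 10).

**Steps most likely to fail**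

**1. Step 5.**
- What may go wrong: slow or no turnover at the crowded tetrasubstituted C1=C2 bond; binding of the indenide to rhodium; too small a rate gap between the two enantiomers; slow amine-induced epimerisation at C1 of the product.
- Fallback (known chemistry, with racemisation and reduction decoupled): it sets out from 7. The hydrogenation is run without amine, with the same catalyst family and Zn(OTf)2 as promoter, as a plain kinetic resolution to about half conversion. This gives 9 and leaves the slow-reacting enantiomer, (R)-hexa-O-benzylcaraphenol C F1. F1 is separated, racemised in a separate flask with Et3N back to 7, and resubmitted. The fallback comes back to the route at 9.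

**2. Step 3.**
- What may go wrong: attack of the carbenoid at the position between the two benzyloxy groups or on the rings of the product; loss of the diazo compound by Wolff rearrangement or azine formation.
- Fallback (regiochemistry fixed by a halogen, polarity of the union reversed, a different ring closure): it sets out from 2 and 3.
  - Sonogashira coupling of 2 with commercial 1-(benzyloxy)-4-ethynylbenzene gives the tolane 1,3-bis(benzyloxy)-5-{[4-(benzyloxy)phenyl]ethynyl}benzene F2.
  - NBS brominates F2 para to a benzyloxy group and next to the slim alkyne, giving 1,5-bis(benzyloxy)-2-bromo-3-{[4-(benzyloxy)phenyl]ethynyl}benzene F3.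
  - Pd-catalysed α-arylation of the enolate of 3 with this bromide (bulky trialkylphosphine, NaOtBu) gives the alkynyl ketone rac-2-[2,4-bis(benzyloxy)-6-{[4-(benzyloxy)phenyl]ethynyl}phenyl]-2-[3,5-bis(benzyloxy)phenyl]-1-[4-(benzyloxy)phenyl]ethan-1-one F4.
  - Ring-closing alkyne–carbonyl metathesis (cationic gold or In(OTf)3, DCE) then forms C1=C2 and moves the oxygen to the former alkyne carbon. This comes back to the route at 7 and bypasses 4, 5 and 6.

**3. Step 6.**
- What may go wrong: over-reduction of the ketone, or epimerisation at C1 on the catalyst surface, during the long exposure needed to cleave six benzyl ethers.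
- Fallback (deprotection moved ahead of the stereochemistry): it sets out from 7. The benzyl groups are removed while no stereocentre is fixed, with BCl3 and pentamethylbenzene in CH2Cl2 at −78 °C, to give caraphenol C F5. F5 is then hydrogenated under the conditions of step 5 or of its fallback. This comes back to the route at 10, so that no reaction follows the setting of C1.

**Further compounds**

F1 | step 5 | (R)-hexa-O-benzylcaraphenol C, {(1R)-1-[3,5-bis(benzyloxy)phenyl]-5,7-bis(benzyloxy)-2-[4-(benzyloxy)phenyl]-1H-inden-3-yl}[4-(benzyloxy)phenyl]methanone | O=C(c1ccc(OCc3ccccc3)cc1)C=1c2cc(OCc3ccccc3)cc(OCc3ccccc3)c2[C@H](c2cc(OCc3ccccc3)cc(OCc3ccccc3)c2)C=1c1ccc(OCc3ccccc3)cc1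
F2 | step 3 | 1,3-bis(benzyloxy)-5-{[4-(benzyloxy)phenyl]ethynyl}benzene | C(#Cc1cc(OCc2ccccc2)cc(OCc2ccccc2)c1)c1ccc(OCc2ccccc2)cc1
F3 | step 3 | 1,5-bis(benzyloxy)-2-bromo-3-{[4-(benzyloxy)phenyl]ethynyl}benzene | Brc1c(OCc2ccccc2)cc(OCc2ccccc2)cc1C#Cc1ccc(OCc2ccccc2)cc1
F4 | step 3 | rac-2-[2,4-bis(benzyloxy)-6-{[4-(benzyloxy)phenyl]ethynyl}phenyl]-2-[3,5-bis(benzyloxy)phenyl]-1-[4-(benzyloxy)phenyl]ethan-1-one | O=C(c1ccc(OCc2ccccc2)cc1)C(c1cc(OCc2ccccc2)cc(OCc2ccccc2)c1)c1c(OCc2ccccc2)cc(OCc2ccccc2)cc1C#Cc1ccc(OCc2ccccc2)cc1
F5 | step 6 | rac-caraphenol C, [1-(3,5-dihydroxyphenyl)-5,7-dihydroxy-2-(4-hydroxyphenyl)-1H-inden-3-yl](4-hydroxyphenyl)methanone | O=C(c1ccc(O)cc1)C1=C(c2ccc(O)cc2)C(c2cc(O)cc(O)c2)c2c(O)cc(O)cc12
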